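Its constants were chosen freely; no experiment stands behind them.

Compare the pool of substrate with one concentration before reckoning anything else: that comparison shows which order the rate has.

substrate 20 mM; gas phase 2.5 mM (held); catalyst 40 µM; time 10 d

* amount of target at 10 d, in percent of the substrate charged
* the change that raises the amount of target at 10 d, in percent of the substrate charged most ("none" if none brings more than 2 percentage points) (dusk / dawn / winter / none)
* amount of target at 10 d, in percent of the substrate charged, after winter

- dusk: doubling the saturation concentration of gas phase, all else as stated
- dawn: doubling the transfer coefficient of step 1, all else as stated
- winter: doubling the amount of catalyst, all else as stated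

- at the start none of the gas is dissolved
- run time (flask): 10 d

In this flask gas enters solution and is either captured on the catalyst with substrate, making target, or decomposes, while substrate shares itself with the dormant form. The relaxation half-life 0.428 d is shorter than the run, so I treated substrate and dormant form as one equilibrated pool. The half-life of dissolved gas by decomposition, 0.52 d, is also shorter than the run, so I held [dissolved gas] where transfer balances removal. That gave me the break-even pool, the pool at which the first-order constant for capture of dissolved gas equals the transfer coefficient plus the decomposition constant, 6.83 mM. Far above it the rate is zero order in substrate, far below it pseudo-first-order.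

I went two ways. Treating transfer as the rate-limiting step throughout, the supply 22.2 mM is 111% of the charge. Treating the run as first order gave 96.1%. They parted, and the first plainly cheats, since it exceeds the charge; the second cheats too, because the flask starts above break-even. Adding both terms gave my rule: pool consumed plus break-even pool times ln(starting pool over present pool) equals the supply. From a trial remainder 6.67 mM, one Newton correction left 5.99 mM, so target 70.0%. With the break-even pool halved, winter gave 81.9%. Dusk doubles the supply at the same break-even pool, while dawn doubles the supply too but raises that pool to 9.54 mM, so I chose dusk.

The forecast said 68%, dusk and 79%, both figures below mine, holding that dusk “doubles the gas supply without increasing the loss constant”.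

    gas phase ⇌ dissolved gas, rate k1*(csat - [dissolved gas]) (k1 = 0.037 h⁻¹, csat = 2.5 mM)
    substrate + dissolved gas + catalyst → catalyst + target (k2 = 6.3 × 10⁵ M⁻² h⁻¹)
    substrate ⇌ dormant form (K3 = 0.85, k3 = 0.031 h⁻¹)
    dissolved gas → decomposed reagent (k4 = 0.056 h⁻¹)

The flask gave 68.0%, 79.5% after winter, and dusk best by 26 percentage points. In this flask, substrate 15.8% and dormant form 16.2% stood at 10.0 d. That pool, 6.39 mM, lies near the break-even pool 6.83 mM. For the neighbour flask with 34 mM of substrate, the same break-even pool and supply, a trial of 17.0 mM corrected once left 16.7 mM, so target 50.9%; the simulation gave 50.3%.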